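Ring B (the middle ring, whose C1' carries the ester carbonyl C7') is read as a latent cyclohexane-1,3-dione: C7'–C1'–C2'(O)–C3' is an acetoacetyl unit and C4'(O)–C5'–C6'(CH3) a crotonyl unit. Ring B is grown directly on the ring A phenol. In one operation the enolate of aryl acetoacetate 7 adds to methyl crotonate (bond C1'–C6') and the acetyl carbon closes onto the crotonate carbonyl (bond C3'–C4'), giving dihydro ring B dione 10 with the A–B depside link in place. Precursor 7 is the acetoacetate of methyl 4-hydroxy-2-methoxy-6-methylbenzoate. Aromatization, 4'-O-acylation with benzyl-protected ring C, 2'-O-methylation and hydrogenolysis finish the tridepside.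

Key step: step 5

Remark on the chemistry: locants with one prime belong to ring B and with two primes to ring C; dione 10 is racemic and is drawn as its triketo tautomer, although enol forms are expected to dominate.

Step 1
Reactants: 1 methyl 2,4-dihydroxy-6-methylbenzoate (methyl orsellinate)
Product: 2 methyl 4-(benzyloxy)-2-hydroxy-6-methylbenzoate
Conditions: BnBr (1.05 equiv), K2CO3, acetone, reflux
Reagents that add atoms: benzyl bromide, BrCc1ccccc1
Why: Williamson etherification; the 4-hydroxyl is not hydrogen-bonded to the ester carbonyl, so it is the more acidic and more nucleophilic phenol and should be benzylated selectively by one equivalent of halide.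

Step 2
Reactants: 2 methyl 4-(benzyloxy)-2-hydroxy-6-methylbenzoate
Product: 3 methyl 4-(benzyloxy)-2-methoxy-6-methylbenzoate
Conditions: MeI (3 equiv), K2CO3, DMF, 50 °C
Reagents that add atoms: iodomethane, CI
Why: Williamson etherification of the remaining chelated phenol, which needs excess MeI and warming but has no competing site.

Step 3
Reactants: 3 methyl 4-(benzyloxy)-2-methoxy-6-methylbenzoate
Product: 4 methyl 4-hydroxy-2-methoxy-6-methylbenzoate
Conditions: H2 (1 atm), 10% Pd/C, EtOAc–MeOH, rt
Reagents that add atoms: none
Why: Catalytic hydrogenolysis of the benzyl aryl ether; the methyl ester, the methyl ether and the arene are inert under these conditions.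

Step 4
Reactants: 4 methyl 4-hydroxy-2-methoxy-6-methylbenzoate, 5 2,2,6-trimethyl-4H-1,3-dioxin-4-one
Product: 7 methyl 2-methoxy-6-methyl-4-(3-oxobutanoyloxy)benzoate, via acetylketene 6 (not isolated)
Conditions: 5 (1.3 equiv), xylene, 135 °C, acetone distilled off
Reagents that add atoms: none
Why: Acetoacetylation by acylketene transfer; thermal retro-hetero-Diels–Alder cleavage of the dioxinone releases acetylketene, which the phenol traps under neutral conditions while removal of acetone drives the exchange.

Step 5
Reactants: 7 methyl 2-methoxy-6-methyl-4-(3-oxobutanoyloxy)benzoate, 8 methyl (E)-but-2-enoate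
Product: 10 methyl 2-methoxy-6-methyl-4-{[(1S*,6R*)-6-methyl-2,4-dioxocyclohexane-1-carbonyl]oxy}benzoate (racemic trans isomer), via acyclic Michael adduct 9 (not isolated)
Conditions: NaH (1.0 equiv, no excess), THF, 0 °C; then 8 (1.2 equiv), 0 °C → rt (→ 45 °C if slow); cold aq. HCl work-up (pH 3)
Reagents that add atoms: none
Why: Deprotonation of 7 between its two carbonyls gives a chelated sodium enolate that adds through C1' to the β-carbon of 8 (Michael addition, C1'–C6'); the ester enolate so formed is relayed by proton transfer to the acetyl methyl group, and this terminal enolate attacks the crotonate ester carbonyl (intramolecular Claisen condensation, C3'–C4') with loss of methoxide. The closest known reaction is the acetoacetate–crotonate annulation that gives alkyl dihydroorsellinates, here run on an aryl acetoacetate. The six-membered ring closes in the 6-(enolendo)-exo-trig mode, since both enolate carbons C3' and C2' lie inside the new ring and the attacked C4'=O is exocyclic to it. The stereocenters C1' and C6' arise racemic; C1', flanked by a ketone and the ester, equilibrates to the trans diequatorial arrangement relative to the C6' methyl group (thermodynamic control), and both centers disappear on aromatization. The step needs chemoselectivity for the aryl ester, secured by using no more than one equivalent of a non-nucleophilic hydride base in an aprotic solvent: no alkoxide exists before the ring closure, and the methoxide then released is protonated immediately by the far more acidic dione. Regioselectivity follows from the structure, because C1' is the only soft nucleophilic carbon and closure through C3' is the only six-membered option.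

Step 6
Reactants: 10 methyl 2-methoxy-6-methyl-4-{[(1S*,6R*)-6-methyl-2,4-dioxocyclohexane-1-carbonyl]oxy}benzoate
Product: 12 methyl 4-[(2,4-dihydroxy-6-methylbenzoyl)oxy]-2-methoxy-6-methylbenzoate, via 3'-bromo dione 11 (not isolated)
Conditions: CuBr2 (2.1 equiv), LiBr (1 equiv), MeCN, rt → 60 °C
Reagents that add atoms: none
Why: Oxidative aromatization by α-bromination and dehydrobromination; CuBr2 brominates the enolized 1,3-dione at C3', enolization toward C5' allows 1,4-loss of HBr, and tautomerization of the dienone gives the resorcinol with both stereocenters erased, while two equivalents of CuBr2 deliver only one bromine and so limit ring bromination of the product.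

Step 7
Reactants: 13 2,4-dihydroxy-6-methylbenzoic acid (orsellinic acid)
Product: 14 benzyl 2,4-bis(benzyloxy)-6-methylbenzoate
Conditions: BnBr (3.3 equiv), K2CO3 (4 equiv), DMF, rt then 60 °C
Reagents that add atoms: benzyl bromide, BrCc1ccccc1
Why: Exhaustive Williamson-type O-benzylation of the carboxylate and both phenols; starting at room temperature esterifies the carboxylate before heating, which should prevent decarboxylation.

Step 8
Reactants: 14 benzyl 2,4-bis(benzyloxy)-6-methylbenzoate
Product: 15 2,4-bis(benzyloxy)-6-methylbenzoic acid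
Conditions: KOH (excess), DMSO–H2O (4:1), 90 °C; then aq. HCl
Reagents that add atoms: potassium hydroxide, [K+].[OH-]
Why: Saponification (acyl–oxygen cleavage by hydroxide) of the di-ortho-substituted benzyl ester under forcing alkaline conditions, to which the benzyl ethers are stable.

Step 9
Reactants: 12 methyl 4-[(2,4-dihydroxy-6-methylbenzoyl)oxy]-2-methoxy-6-methylbenzoate, 15 2,4-bis(benzyloxy)-6-methylbenzoic acid
Product: 17 methyl 4-({4-[(2,4-bis(benzyloxy)-6-methylbenzoyl)oxy]-2-hydroxy-6-methylbenzoyl}oxy)-2-methoxy-6-methylbenzoate, via 2,4-bis(benzyloxy)-6-methylbenzoyl chloride 16 (not isolated)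
Conditions: 15 (1.2 equiv), (COCl)2, DMF (cat.), CH2Cl2, 0 °C → rt, evaporate; then 12, pyridine, CH2Cl2, 0 °C → rt
Reagents that add atoms: none
Why: Acid chloride formation followed by O-acylation of a phenol (Schotten–Baumann-type esterification in pyridine); the 4'-hydroxyl should react selectively because the 2'-hydroxyl is hydrogen-bonded to the C7' carbonyl and shielded by it.

Step 10
Reactants: 17 methyl 4-({4-[(2,4-bis(benzyloxy)-6-methylbenzoyl)oxy]-2-hydroxy-6-methylbenzoyl}oxy)-2-methoxy-6-methylbenzoate
Product: 18 methyl 4-({4-[(2,4-bis(benzyloxy)-6-methylbenzoyl)oxy]-2-methoxy-6-methylbenzoyl}oxy)-2-methoxy-6-methylbenzoate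
Conditions: MeI (5 equiv), K2CO3 (2 equiv), acetone, reflux
Reagents that add atoms: iodomethane, CI
Why: Williamson etherification of the last free (chelated) phenol; both depside carbonyls carry two ortho substituents and should resist attack by phenoxide or carbonate in the weakly polar medium.

Step 11
Reactants: 18 methyl 4-({4-[(2,4-bis(benzyloxy)-6-methylbenzoyl)oxy]-2-methoxy-6-methylbenzoyl}oxy)-2-methoxy-6-methylbenzoate
Product: 19 methyl 4-({4-[(2,4-dihydroxy-6-methylbenzoyl)oxy]-2-methoxy-6-methylbenzoyl}oxy)-2-methoxy-6-methylbenzoate (CNP0514431.0)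
Conditions: H2 (1 atm), 10% Pd/C, EtOAc–THF, rt
Reagents that add atoms: none
Why: Catalytic hydrogenolysis of the two benzyl aryl ethers under neutral conditions, which leaves aryl esters, the methyl ester and the methyl ethers untouched and frees the ring C resorcinol as the last operation.

Compound list
1 | methyl 2,4-dihydroxy-6-methylbenzoate (methyl orsellinate) | COC(=O)c1c(C)cc(O)cc1O | starting material
2 | methyl 4-(benzyloxy)-2-hydroxy-6-methylbenzoate | COC(=O)c1c(C)cc(OCc2ccccc2)cc1O | intermediate
3 | methyl 4-(benzyloxy)-2-methoxy-6-methylbenzoate | COC(=O)c1c(C)cc(OCc2ccccc2)cc1OC | intermediate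
4 | methyl 4-hydroxy-2-methoxy-6-methylbenzoate | COC(=O)c1c(C)cc(O)cc1OC | intermediate
5 | 2,2,6-trimethyl-4H-1,3-dioxin-4-one | CC1=CC(=O)OC(C)(C)O1 | starting material
6 | acetylketene (but-1-ene-1,3-dione), not isolated | CC(=O)C=C=O | intermediate
7 | methyl 2-methoxy-6-methyl-4-(3-oxobutanoyloxy)benzoate | COC(=O)c1c(C)cc(OC(=O)CC(C)=O)cc1OC | intermediate
8 | methyl (E)-but-2-enoate | C/C=C/C(=O)OC | starting material
9 | 1-[3-methoxy-4-(methoxycarbonyl)-5-methylphenyl] 5-methyl 2-acetyl-3-methylpentanedioate (acyclic Michael adduct, present as its sodium enolate, mixture of diastereomers, not isolated) | COC(=O)CC(C)C(C(C)=O)C(=O)Oc1cc(C)c(C(=O)OC)c(OC)c1 | intermediate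
10 | methyl 2-methoxy-6-methyl-4-{[(1S*,6R*)-6-methyl-2,4-dioxocyclohexane-1-carbonyl]oxy}benzoate (racemic, trans; one enantiomer drawn) | COC(=O)c1c(C)cc(OC(=O)[C@H]2[C@H](C)CC(=O)CC2=O)cc1OC | intermediate
11 | methyl 4-[(3-bromo-6-methyl-2,4-dioxocyclohexane-1-carbonyl)oxy]-2-methoxy-6-methylbenzoate (mixture of stereoisomers, not isolated) | COC(=O)c1c(C)cc(OC(=O)C2C(C)CC(=O)C(Br)C2=O)cc1OC | intermediate
12 | methyl 4-[(2,4-dihydroxy-6-methylbenzoyl)oxy]-2-methoxy-6-methylbenzoate | COC(=O)c1c(C)cc(OC(=O)c2c(C)cc(O)cc2O)cc1OC | intermediate
13 | 2,4-dihydroxy-6-methylbenzoic acid (orsellinic acid) | Cc1cc(O)cc(O)c1C(=O)O | starting material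
14 | benzyl 2,4-bis(benzyloxy)-6-methylbenzoate | Cc1cc(OCc2ccccc2)cc(OCc2ccccc2)c1C(=O)OCc1ccccc1 | intermediate
15 | 2,4-bis(benzyloxy)-6-methylbenzoic acid | Cc1cc(OCc2ccccc2)cc(OCc2ccccc2)c1C(=O)O | intermediate
16 | 2,4-bis(benzyloxy)-6-methylbenzoyl chloride (not isolated) | Cc1cc(OCc2ccccc2)cc(OCc2ccccc2)c1C(=O)Cl | intermediate
17 | methyl 4-({4-[(2,4-bis(benzyloxy)-6-methylbenzoyl)oxy]-2-hydroxy-6-methylbenzoyl}oxy)-2-methoxy-6-methylbenzoate | COC(=O)c1c(C)cc(OC(=O)c2c(C)cc(OC(=O)c3c(C)cc(OCc4ccccc4)cc3OCc3ccccc3)cc2O)cc1OC | intermediate
18 | methyl 4-({4-[(2,4-bis(benzyloxy)-6-methylbenzoyl)oxy]-2-methoxy-6-methylbenzoyl}oxy)-2-methoxy-6-methylbenzoate | COC(=O)c1c(C)cc(OC(=O)c2c(C)cc(OC(=O)c3c(C)cc(OCc4ccccc4)cc3OCc3ccccc3)cc2OC)cc1OC | intermediate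
19 | methyl 4-({4-[(2,4-dihydroxy-6-methylbenzoyl)oxy]-2-methoxy-6-methylbenzoyl}oxy)-2-methoxy-6-methylbenzoate | COC(=O)c1c(C)cc(OC(=O)c2c(C)cc(OC(=O)c3c(C)cc(O)cc3O)cc2OC)cc1OC | target

Total step count: 11
Longest linear sequence: 9 steps (steps 1–6, then 9–11, from methyl orsellinate); steps 7 and 8 form the ring C branch.

Steps most likely to fail

1. Step 5. The sodium enolate of the aryl acetoacetate may expel the ring A phenoxide by elimination through acetylketene. That loss becomes irreversible once the methanol liberated in the ring closure traps the ketene. Conjugate addition to the β-methyl acrylate may also be too slow below the temperature at which this cleavage sets in.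
Fallback (classical stepwise depside assembly; sets out from 3, uses 4 and 16, comes back at 18): ester 3 would be saponified (KOH, aq. DMSO, 90 °C; HCl) to 4-(benzyloxy)-2-methoxy-6-methylbenzoic acid F1. F1 would be condensed with phenol 4 (DCC, DMAP cat., CH2Cl2, Steglich esterification) to methyl 4-{[4-(benzyloxy)-2-methoxy-6-methylbenzoyl]oxy}-2-methoxy-6-methylbenzoate F2. Hydrogenolysis (H2, Pd/C, EtOAc) would give methyl 4-[(4-hydroxy-2-methoxy-6-methylbenzoyl)oxy]-2-methoxy-6-methylbenzoate F3. Acylation of F3 with acid chloride 16 (made from 15 as in step 9; pyridine, CH2Cl2) would deliver 18, from which step 11 follows.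

2. Step 6. Bromination may not stop after one equivalent: further ring bromination of the very electron-rich resorcinol, or incomplete loss of HBr from the bromo dione, would give mixtures, and the HBr formed could slowly attack the aryl ester.
Fallback (deliberate over-bromination and reductive debromination; sets out from 10, comes back at 12): 10 would be treated with Br2 (3 equiv) in AcOH at rt to aromatize and brominate both free ring B positions, giving methyl 4-[(3,5-dibromo-2,4-dihydroxy-6-methylbenzoyl)oxy]-2-methoxy-6-methylbenzoate F4. Hydrogenolytic debromination (H2, Pd/C, NaOAc, EtOAc–MeOH) would then return resorcinol 12.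

3. Step 10. Alkylation of the hydrogen-bonded 2'-phenoxide may be slow, so that base-induced ester interchange between depside units or a Smiles-type aryl migration onto ring A could compete and scramble the tridepside.
Fallback (ether formation without any phenoxide; sets out from 17, comes back at 18): the Williamson alkylation would be replaced by a Mitsunobu etherification of 17 with methanol (PPh3, DIAD, THF, 0 °C → rt), a redox condensation under neutral conditions that forms the same 2'-O-methyl ether 18 directly. It passes through no compound outside the list (none F0).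

Further compounds
F1 | step 5 | 4-(benzyloxy)-2-methoxy-6-methylbenzoic acid | COc1cc(OCc2ccccc2)cc(C)c1C(=O)O
F2 | step 5 | methyl 4-{[4-(benzyloxy)-2-methoxy-6-methylbenzoyl]oxy}-2-methoxy-6-methylbenzoate | COC(=O)c1c(C)cc(OC(=O)c2c(C)cc(OCc3ccccc3)cc2OC)cc1OC
F3 | step 5 | methyl 4-[(4-hydroxy-2-methoxy-6-methylbenzoyl)oxy]-2-methoxy-6-methylbenzoate | COC(=O)c1c(C)cc(OC(=O)c2c(C)cc(O)cc2OC)cc1OC
F4 | step 6 | methyl 4-[(3,5-dibromo-2,4-dihydroxy-6-methylbenzoyl)oxy]-2-methoxy-6-methylbenzoate | COC(=O)c1c(C)cc(OC(=O)c2c(C)c(Br)c(O)c(Br)c2O)cc1OC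
F0 | step 10 | none | none
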